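**Plan**

- Retrosynthesis: the sulfate S–O bonds at O3 and O3' and the 4'-O-benzyl bond are cut first, then the 5-O-methyl bond and the two MOM acetals, then O1–C2 of ring C, and last the O1–C8a and C4–C4a bonds that tie ring A to the C4–C3–C2–ring B chain.
- Enabling feature: O1 and the C4 carbonyl stand on the adjacent ring A carbons C8a and C4a, and the C5 oxygen stands next to C4a. A 3-alkoxybenzyne returns exactly this pattern when a carboxylate oxygen adds at the aryne carbon remote from the alkoxy group and the acyl group then moves to the carbon beside it.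
- Forward: aryne precursor 7 (three steps from 3,5-dimethoxyphenol) and the α-(methoxymethoxy)cinnamic acid 15 (five steps from methyl glycolate and 4-(benzyloxy)-3-hydroxybenzaldehyde) are joined by aryne insertion into the acid C–O bond to give the open 2'-hydroxychalcone 18. Ring C is the only ring made; it is closed and aromatised afterwards with I2/DMSO.
- End game: chelation-controlled 5-O-demethylation with MOM removal, double O-sulfation at O3 and O3', hydrogenolysis of the 4'-benzyl ether.
- Stereochemistry: the target has no stereocentre. The only stereo-element on the way, the Z enol ether of 14, 15 and 18, is set thermodynamically in step 7 and disappears on ring closure.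

Key step: step 9

Remark: the aryl hydrogen sulfates 23 and 24 are prepared and handled as disodium salts and are named and drawn in the acid form of the target structure, which the last operation releases by cold exchange on an acid resin; lithium, caesium and magnesium salts of numbered compounds (enolate, carboxylates, phenoxides, the aryllithium of step 2) are not numbered separately.

**Route**

Step 1
Reactants: 1 3,5-dimethoxyphenol
Product: 2 3,5-dimethoxyphenyl N-(propan-2-yl)carbamate
Conditions: i-PrNCO, Et3N (cat.), CH2Cl2, rt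
Reagents that add atoms: isopropyl isocyanate, CC(C)N=C=O
Why: Base-catalysed addition of a phenol to an isocyanate (carbamoylation) installs an N-isopropyl carbamate, a strong ortho-directing group that can later be removed under mild basic conditions.

Step 2
Reactants: 2 3,5-dimethoxyphenyl N-(propan-2-yl)carbamate
Product: 5 3,5-dimethoxy-2-(trimethylsilyl)phenyl N-(propan-2-yl)carbamate, via N-silyl carbamate 3 (not isolated), via N-silyl C-silyl carbamate 4 (not isolated)
Conditions: TBSOTf, TMEDA, Et2O, 0 °C to rt; then n-BuLi, TMEDA, −78 °C; then TMSCl, −78 °C to rt; aq. NaHSO4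
Reagents that add atoms: chlorotrimethylsilane, C[Si](C)(C)Cl
Why: Directed ortho-metalation of the in situ N-silylated carbamate, in which the carbamate and the 3-methoxy group cooperate to direct lithiation to C2 between them rather than to C4 between the two weaker methoxy directors, followed by trapping with TMSCl and hydrolysis of the N–Si bond in the acidic work-up.

Step 3
Reactants: 5 3,5-dimethoxy-2-(trimethylsilyl)phenyl N-(propan-2-yl)carbamate
Product: 7 3,5-dimethoxy-2-(trimethylsilyl)phenyl trifluoromethanesulfonate, via 3,5-dimethoxy-2-(trimethylsilyl)phenol 6 (not isolated)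
Conditions: Et2NH, DBU, MeCN, 40 °C; then PhNTf2, rt
Reagents that add atoms: N-phenylbis(trifluoromethanesulfonimide), O=S(=O)(N(c1ccccc1)S(=O)(=O)C(F)(F)F)C(F)(F)F
Why: Base-induced E1cB cleavage of the N-monoalkyl carbamate, with the isocyanate scavenged by Et2NH, frees the hindered silylphenol, whose phenoxide is triflated in the same flask by PhNTf2, the standard one-pot route to ortho-silylaryl triflates.

Step 4
Reactants: 8 methyl glycolate
Product: 9 methyl 2-(methoxymethoxy)acetate
Conditions: MOMCl, i-Pr2NEt, CH2Cl2, 0 °C to rt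
Reagents that add atoms: chloromethyl methyl ether, COCCl
Why: Williamson-type O-alkylation of the primary alcohol with the reactive α-chloro ether under amine base gives the MOM ether without touching the methyl ester.

Step 5
Reactants: 10 4-(benzyloxy)-3-hydroxybenzaldehyde
Product: 11 4-(benzyloxy)-3-(methoxymethoxy)benzaldehyde
Conditions: MOMCl, i-Pr2NEt, CH2Cl2, 0 °C to rt
Reagents that add atoms: chloromethyl methyl ether, COCCl
Why: O-Alkylation of the phenol with MOMCl and a hindered amine base gives the aryl MOM ether, which is stable to all the basic steps that follow and removable by acid in the presence of the benzyl ether.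

Step 6
Reactants: 9 methyl 2-(methoxymethoxy)acetate; 11 4-(benzyloxy)-3-(methoxymethoxy)benzaldehyde
Product: 12 methyl 3-[4-(benzyloxy)-3-(methoxymethoxy)phenyl]-3-hydroxy-2-(methoxymethoxy)propanoate (racemic syn/anti mixture)
Conditions: LiN(i-Pr)2 (LDA), THF, −78 °C; then 11, −78 °C; aq. NH4Cl
Reagents that add atoms: none
Why: Aldol addition of the lithium enolate of the α-alkoxy ester to the non-enolisable aryl aldehyde forms the future C2–C3 bond, and the two new stereocentres are left uncontrolled because both are removed in step 7.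

Step 7
Reactants: 12 methyl 3-[4-(benzyloxy)-3-(methoxymethoxy)phenyl]-3-hydroxy-2-(methoxymethoxy)propanoate
Product: 14 methyl (Z)-3-[4-(benzyloxy)-3-(methoxymethoxy)phenyl]-2-(methoxymethoxy)prop-2-enoate, via benzylic mesylate 13 (not isolated)
Conditions: MsCl, Et3N, CH2Cl2, 0 °C; then DBU, rt
Reagents that add atoms: none
Why: Mesylation of the benzylic alcohol followed by DBU-induced E1cB β-elimination gives the trisubstituted enol ether, and because elimination passes through the ester enolate the more stable Z isomer (aryl trans to the ester) is expected from both aldol diastereomers.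

Step 8
Reactants: 14 methyl (Z)-3-[4-(benzyloxy)-3-(methoxymethoxy)phenyl]-2-(methoxymethoxy)prop-2-enoate
Product: 15 (Z)-3-[4-(benzyloxy)-3-(methoxymethoxy)phenyl]-2-(methoxymethoxy)prop-2-enoic acid
Conditions: LiOH·H2O, THF/MeOH/H2O, rt to 40 °C; then 1 M HCl to pH 4, 0 °C
Reagents that add atoms: lithium hydroxide (supplies the acid OH oxygen), [Li+].[OH-]
Why: Saponification of the methyl ester by hydroxide (acyl–oxygen cleavage) leaves the MOM acetals, the benzyl ether and the enol ether geometry untouched, and cautious cold acidification protects the enol acetal.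

Step 9
Reactants: 7 3,5-dimethoxy-2-(trimethylsilyl)phenyl trifluoromethanesulfonate; 15 (Z)-3-[4-(benzyloxy)-3-(methoxymethoxy)phenyl]-2-(methoxymethoxy)prop-2-enoic acid
Product: 18 (Z)-3-[4-(benzyloxy)-3-(methoxymethoxy)phenyl]-1-(2-hydroxy-4,6-dimethoxyphenyl)-2-(methoxymethoxy)prop-2-en-1-one, via 3,5-dimethoxybenzyne 16 (not isolated), via caesium aryl anion 17 (not isolated)
Conditions: CsF (4 equiv), THF, 125 °C, sealed tube
Reagents that add atoms: none
Why: Fluoride removes the silyl group of 7 and triflate leaves to give aryne 16; the caesium carboxylate of 15 adds through oxygen at the aryne carbon remote from the flanking methoxy group (O1–C8a), and the aryl anion 17 attacks its own ester carbonyl through a four-membered alkoxide whose collapse moves the acyl group from oxygen to carbon (C4–C4a) and frees the phenoxide. The closest known reaction type is the fluoride-induced insertion of arynes into the C–O bond of carboxylic acids, which gives ortho-hydroxyaryl ketones from aliphatic, aromatic and unsaturated acids. No ring is closed and no stereocentre is formed: the α-alkoxy donor and the electron-rich β-aryl group make the enone β-carbon a poor acceptor, so the phenoxide should stay open, and any cyclised material (flavanone 19) would be converted by step 10 as well. The selectivity needed is regiochemical, oxygen at C8a and acyl at C4a between OH and OMe. It is secured because 16 is the only aryne that 7 can give and because attack meta to the flanking methoxy group places the developing negative charge ortho to that inductively withdrawing oxygen, the normal outcome for 3-alkoxybenzynes. The enol ether, the MOM acetals and the benzyl ether are inert to CsF in hot THF.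

Step 10
Reactants: 18 (Z)-3-[4-(benzyloxy)-3-(methoxymethoxy)phenyl]-1-(2-hydroxy-4,6-dimethoxyphenyl)-2-(methoxymethoxy)prop-2-en-1-one
Product: 20 2-[4-(benzyloxy)-3-(methoxymethoxy)phenyl]-5,7-dimethoxy-3-(methoxymethoxy)-4H-chromen-4-one, via 3-alkoxyflavanone 19 (not isolated)
Conditions: I2 (10 mol%), DMSO, 120 °C
Reagents that add atoms: none
Why: Iodine-catalysed oxidative cyclisation of a 2'-hydroxychalcone, in which 6-endo oxa-Michael closure (O1–C2) gives the flavanone, iodination at C3 and loss of HI give the flavone and DMSO reoxidises HI, so that the acid level stays low for the MOM groups, whose partial loss after ring closure would be harmless because step 11 removes them.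

Step 11
Reactants: 20 2-[4-(benzyloxy)-3-(methoxymethoxy)phenyl]-5,7-dimethoxy-3-(methoxymethoxy)-4H-chromen-4-one
Product: 22 2-[4-(benzyloxy)-3-hydroxyphenyl]-3,5-dihydroxy-7-methoxy-4H-chromen-4-one (rhamnetin 4'-benzyl ether), via 3'-MOM-protected 5-hydroxyflavonol 21 (not isolated)
Conditions: MgI2·OEt2, toluene/THF, 80 °C; then 3 M HCl, MeOH/THF, 50 °C
Reagents that add atoms: none
Why: Chelation-controlled ether cleavage, in which magnesium bound to the C4 carbonyl activates the flanking 5-OMe and 3-OMOM groups for attack by iodide while the 7-OMe and the remote benzyl ether are not activated, followed by acid-catalysed acetal exchange in methanol that removes the 3'-MOM group and any MOM group that survived the first stage.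

Step 12
Reactants: 22 2-[4-(benzyloxy)-3-hydroxyphenyl]-3,5-dihydroxy-7-methoxy-4H-chromen-4-one
Product: 23 2-[4-(benzyloxy)-3-(sulfooxy)phenyl]-5-hydroxy-7-methoxy-4-oxo-4H-chromen-3-yl hydrogen sulfate (isolated as the disodium salt)
Conditions: SO3·pyridine (excess), pyridine, 60 °C; then aq. NaHCO3, Sephadex LH-20
Reagents that add atoms: sulfur trioxide–pyridine complex, O=S(=O)([O-])[n+]1ccccc1
Why: O-Sulfation of phenolic and enolic hydroxyls with a sulfur trioxide–amine complex converts the 3-OH and 3'-OH, while the 5-OH, held in a strong hydrogen bond to the C4 carbonyl, is the least reactive hydroxyl of a flavonol and the 4'-oxygen is blocked as its benzyl ether.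

Step 13
Reactants: 23 2-[4-(benzyloxy)-3-(sulfooxy)phenyl]-5-hydroxy-7-methoxy-4-oxo-4H-chromen-3-yl hydrogen sulfate (disodium salt)
Product: 24 target
Conditions: H2 (1 atm), 10% Pd/C, MeOH/H2O, rt; then Dowex 50W (H+ form), 0 °C, lyophilise
Reagents that add atoms: none
Why: Catalytic hydrogenolysis of the aryl benzyl ether over Pd/C frees the 4'-OH, the sulfate salts, the flavone C2–C3 double bond and the methyl ether being stable to one atmosphere of hydrogen at room temperature, and cold cation exchange gives the hydrogen sulfate form (the disodium salt is the form to store).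

**Compound list**

1 | 3,5-dimethoxyphenol | COc1cc(O)cc(OC)c1 | starting material
2 | 3,5-dimethoxyphenyl N-(propan-2-yl)carbamate | COc1cc(OC)cc(OC(=O)NC(C)C)c1 | intermediate
3 | 3,5-dimethoxyphenyl N-(tert-butyldimethylsilyl)-N-(propan-2-yl)carbamate | COc1cc(OC)cc(OC(=O)N(C(C)C)[Si](C)(C)C(C)(C)C)c1 | intermediate
4 | 3,5-dimethoxy-2-(trimethylsilyl)phenyl N-(tert-butyldimethylsilyl)-N-(propan-2-yl)carbamate | COc1cc(OC)c([Si](C)(C)C)c(OC(=O)N(C(C)C)[Si](C)(C)C(C)(C)C)c1 | intermediate
5 | 3,5-dimethoxy-2-(trimethylsilyl)phenyl N-(propan-2-yl)carbamate | COc1cc(OC)c([Si](C)(C)C)c(OC(=O)NC(C)C)c1 | intermediate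
6 | 3,5-dimethoxy-2-(trimethylsilyl)phenol | COc1cc(OC)c([Si](C)(C)C)c(O)c1 | intermediate
7 | 3,5-dimethoxy-2-(trimethylsilyl)phenyl trifluoromethanesulfonate | COc1cc(OC)c([Si](C)(C)C)c(OS(=O)(=O)C(F)(F)F)c1 | intermediate
8 | methyl glycolate (methyl 2-hydroxyacetate) | COC(=O)CO | starting material
9 | methyl 2-(methoxymethoxy)acetate | COCOCC(=O)OC | intermediate
10 | 4-(benzyloxy)-3-hydroxybenzaldehyde | O=Cc1ccc(OCc2ccccc2)c(O)c1 | starting material
11 | 4-(benzyloxy)-3-(methoxymethoxy)benzaldehyde | COCOc1cc(C=O)ccc1OCc1ccccc1 | intermediate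
12 | methyl 3-[4-(benzyloxy)-3-(methoxymethoxy)phenyl]-3-hydroxy-2-(methoxymethoxy)propanoate, racemic syn/anti mixture | COCOC(C(=O)OC)C(O)c1ccc(OCc2ccccc2)c(OCOC)c1 | intermediate
13 | methyl 3-[4-(benzyloxy)-3-(methoxymethoxy)phenyl]-3-(methanesulfonyloxy)-2-(methoxymethoxy)propanoate, diastereomer mixture | COCOC(C(=O)OC)C(OS(C)(=O)=O)c1ccc(OCc2ccccc2)c(OCOC)c1 | intermediate
14 | methyl (Z)-3-[4-(benzyloxy)-3-(methoxymethoxy)phenyl]-2-(methoxymethoxy)prop-2-enoate | COC(=O)/C(OCOC)=C/c1ccc(OCc2ccccc2)c(OCOC)c1 | intermediate
15 | (Z)-3-[4-(benzyloxy)-3-(methoxymethoxy)phenyl]-2-(methoxymethoxy)prop-2-enoic acid | OC(=O)/C(OCOC)=C/c1ccc(OCc2ccccc2)c(OCOC)c1 | intermediate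
16 | 3,5-dimethoxybenzyne (1,2-didehydro-3,5-dimethoxybenzene) | COC1=CC(OC)=CC#C1 | intermediate
17 | caesium salt of the C2 aryl anion of the 3,5-dimethoxyphenyl ester of acid 15 (anion between the ester oxygen and a methoxy group) | [Cs+].COc1cc(OC)[c-]c(OC(=O)/C(OCOC)=C/c2ccc(OCc3ccccc3)c(OCOC)c2)c1 | intermediate
18 | (Z)-3-[4-(benzyloxy)-3-(methoxymethoxy)phenyl]-1-(2-hydroxy-4,6-dimethoxyphenyl)-2-(methoxymethoxy)prop-2-en-1-one | COc1cc(O)c(C(=O)/C(OCOC)=C/c2ccc(OCc3ccccc3)c(OCOC)c2)c(OC)c1 | intermediate
19 | 2-[4-(benzyloxy)-3-(methoxymethoxy)phenyl]-5,7-dimethoxy-3-(methoxymethoxy)chroman-4-one, racemic cis/trans mixture | COCOC1C(c2ccc(OCc3ccccc3)c(OCOC)c2)Oc2cc(OC)cc(OC)c2C1=O | intermediate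
20 | 2-[4-(benzyloxy)-3-(methoxymethoxy)phenyl]-5,7-dimethoxy-3-(methoxymethoxy)-4H-chromen-4-one | COCOc1c(-c2ccc(OCc3ccccc3)c(OCOC)c2)oc2cc(OC)cc(OC)c2c1=O | intermediate
21 | 2-[4-(benzyloxy)-3-(methoxymethoxy)phenyl]-3,5-dihydroxy-7-methoxy-4H-chromen-4-one | COCOc1cc(-c2oc3cc(OC)cc(O)c3c(=O)c2O)ccc1OCc1ccccc1 | intermediate
22 | 2-[4-(benzyloxy)-3-hydroxyphenyl]-3,5-dihydroxy-7-methoxy-4H-chromen-4-one (rhamnetin 4'-benzyl ether) | COc1cc(O)c2c(=O)c(O)c(-c3ccc(OCc4ccccc4)c(O)c3)oc2c1 | intermediate
23 | 2-[4-(benzyloxy)-3-(sulfooxy)phenyl]-5-hydroxy-7-methoxy-4-oxo-4H-chromen-3-yl hydrogen sulfate | COc1cc(O)c2c(=O)c(OS(=O)(=O)O)c(-c3ccc(OCc4ccccc4)c(OS(=O)(=O)O)c3)oc2c1 | intermediate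
24 | 5-hydroxy-2-[4-hydroxy-3-(sulfooxy)phenyl]-7-methoxy-4-oxo-4H-chromen-3-yl hydrogen sulfate | COc1cc(O)c2c(=O)c(OS(=O)(=O)O)c(-c3ccc(O)c(OS(=O)(=O)O)c3)oc2c1 | target

**Step count**

Total: 13 steps. Longest linear sequence: 9 steps (4, 6, 7, 8, 9, 10, 11, 12, 13 from methyl glycolate; the aldehyde branch 5, 6–13 is equally long; the aryne branch 1, 2, 3, 9–13 has 8).

**Steps most likely to fail**

Step 9. The aryl anion 17 may be protonated by the acid proton (carried as bifluoride) before the acyl shift, which would stop at the aryl ester, and the product phenoxide may be O-arylated by a second aryne. The fallback generates the same ortho-metalated aryl ester by halogen–lithium exchange instead of from an aryne. It sets out from 5 and 15. Ipso-iododesilylation of 5 (ICl, CH2Cl2, −78 °C) should give 2-iodo-3,5-dimethoxyphenyl N-(propan-2-yl)carbamate F1. Carbamate cleavage as in step 3 (Et2NH, DBU, MeCN, 40 °C) frees 2-iodo-3,5-dimethoxyphenol F2. Carbodiimide coupling of F2 with acid 15 (EDC·HCl, DMAP, CH2Cl2) gives 2-iodo-3,5-dimethoxyphenyl (Z)-3-[4-(benzyloxy)-3-(methoxymethoxy)phenyl]-2-(methoxymethoxy)prop-2-enoate F3. Iodine–lithium exchange (n-BuLi, THF, −100 °C) then triggers the anionic Fries-type 1,3 acyl shift from oxygen to carbon, and the route is rejoined at 18.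

Step 10. HI formed in the hot DMSO may cleave the enol MOM ether before ring closure, which would divert the material through the 1,2-diketone to a benzofuranone hemiketal, and ring A may be iodinated. The fallback separates ring closure from oxidation and avoids acid. It sets out from 18: base-mediated oxa-Michael closure (NaOAc, EtOH, reflux) to the flavanone 19, now isolated, then quinone dehydrogenation (DDQ, 1,4-dioxane, reflux) to rejoin the route at 20. No compound outside the list is made (F0).

Step 12. Sulfation of the hydrogen-bonded 3-OH may stay incomplete, the 5-OH may be sulfated under forcing conditions, and the enol-type 3-sulfate may hydrolyse during isolation of a very polar salt. The fallback uses a protected sulfate that can be purified on silica. It sets out from 22: 2,2,2-trichloroethyl chlorosulfate with Et3N and DMAP in THF should give the neutral diester F4, the 3,3'-bis(2,2,2-trichloroethyl) ester of the target's 4'-benzyl ether. Reductive removal of the trichloroethyl groups (Zn, HCO2NH4, MeOH, rt) gives the bis-sulfate, and the route is rejoined at 23.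

**Further compounds**

F1 | step 9 | 2-iodo-3,5-dimethoxyphenyl N-(propan-2-yl)carbamate | COc1cc(OC)c(I)c(OC(=O)NC(C)C)c1
F2 | step 9 | 2-iodo-3,5-dimethoxyphenol | COc1cc(O)c(I)c(OC)c1
F3 | step 9 | 2-iodo-3,5-dimethoxyphenyl (Z)-3-[4-(benzyloxy)-3-(methoxymethoxy)phenyl]-2-(methoxymethoxy)prop-2-enoate | COc1cc(OC)c(I)c(OC(=O)/C(OCOC)=C/c2ccc(OCc3ccccc3)c(OCOC)c2)c1
F0 | step 10 | none | none
F4 | step 12 | 3,3'-bis(2,2,2-trichloroethyl) ester of the target's 4'-benzyl ether | COc1cc(O)c2c(=O)c(OS(=O)(=O)OCC(Cl)(Cl)Cl)c(-c3ccc(OCc4ccccc4)c(OS(=O)(=O)OCC(Cl)(Cl)Cl)c3)oc2c1
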